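**Strategy.** The flavone is disconnected at both bonds of the C4 carbonyl carbon, which sits between C4a of the hexasubstituted ring A and the methoxy-bearing C3 of ring C and can be introduced as carbon monoxide. One palladium-catalysed carbonylative α-arylation joins a symmetric, fully oxygenated ring-A iodide, CO and the enolate of a B-ring α-methoxy ketone, forging C4a–C4 and C4–C3 and giving the C6–C3–C6 skeleton as a 2-methoxy-1,3-diketone. The iodide carries MOM ethers on the oxygens that become O1, 5-OH and 7-OH and methyl ethers at C6 and C8; the ketone carries benzyl ethers at the 4'- and 5'-oxygens. Acid then unmasks ring A and closes ring C, and hydrogenolysis finishes.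

Key step: step 9

Remark: the target has no stereocentre and no configurationally stable axis, so it is achiral; "single enantiomer" is taken to mean the constitution shown, and no stereocontrol is needed.

**Route**

Step 1
Reactants: 1 phloroglucinol
Product: 2 1,3,5-tris(methoxymethoxy)benzene
Conditions: NaH, MOMCl, DMF, 0 °C → rt
Reagents that add atoms: chloromethyl methyl ether, COCCl
Why: Williamson-type O-alkylation of the phenoxides with a hard, oxocarbenium-like electrophile should favour O- over C-alkylation and give the tris-acetal.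

Step 2
Reactants: 2 1,3,5-tris(methoxymethoxy)benzene
Product: 3 2,4-dibromo-1,3,5-tris(methoxymethoxy)benzene
Conditions: NBS (2.05 equiv), DMF, 0 °C → rt, dark
Reagents that add atoms: N-bromosuccinimide, O=C1CCC(=O)N1Br
Why: Electrophilic aromatic bromination of a strongly activated ring whose three C–H positions are equivalent; each bromine slightly deactivates, so two equivalents should stop at the dibromide, and the non-acidic medium spares the MOM acetals.

Step 3
Reactants: 3 2,4-dibromo-1,3,5-tris(methoxymethoxy)benzene
Product: 4 2,4-dimethoxy-1,3,5-tris(methoxymethoxy)benzene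
Conditions: NaOMe (excess), CuI (cat.), MeOH/DMF, 110 °C
Reagents that add atoms: sodium methoxide, [Na+].[O-]C
Why: Ullmann-type copper-catalysed methoxylation of aryl bromides is established for electron-rich, di-ortho-substituted bromides, and the basic medium leaves the MOM ethers intact.

Step 4
Reactants: 4 2,4-dimethoxy-1,3,5-tris(methoxymethoxy)benzene
Product: 6 1-iodo-3,5-dimethoxy-2,4,6-tris(methoxymethoxy)benzene, via aryllithium 5 (not isolated)
Conditions: n-BuLi, THF, 0 °C; then I2, −78 °C → rt
Reagents that add atoms: iodine, II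
Why: Directed ortho-metalation at the only ring C–H, which is flanked and acidified by two coordinating MOM-oxy groups, followed by iodine quench of the aryllithium.

Step 5
Reactants: 7 3,4-bis(benzyloxy)benzaldehyde
Product: 9 3,4-bis(benzyloxy)phenol, via aryl formate 8 (not isolated)
Conditions: mCPBA, CH2Cl2, rt; then K2CO3 (cat.), MeOH, rt
Reagents that add atoms: 3-chloroperoxybenzoic acid, OOC(=O)c1cccc(Cl)c1
Why: Dakin-type Baeyer–Villiger oxidation in which the electron-rich aryl group migrates to oxygen, followed by mild methanolysis of the aryl formate.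

Step 6
Reactants: 9 3,4-bis(benzyloxy)phenol
Product: 10 1,2-bis(benzyloxy)-4-methoxybenzene
Conditions: MeI, K2CO3, DMF, rt
Reagents that add atoms: iodomethane, CI
Why: Williamson ether synthesis by SN2 attack of the phenoxide on iodomethane.

Step 7
Reactants: 10 1,2-bis(benzyloxy)-4-methoxybenzene
Product: 11 1,2-bis(benzyloxy)-4-bromo-5-methoxybenzene
Conditions: NBS (1.05 equiv), MeCN, 0 °C → rt, dark
Reagents that add atoms: N-bromosuccinimide, O=C1CCC(=O)N1Br
Why: Electrophilic aromatic bromination should go to the position ortho to OMe and para to a benzyloxy group, the most activated and least hindered site, while ionic conditions avoid benzylic bromination.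

Step 8
Reactants: 11 1,2-bis(benzyloxy)-4-bromo-5-methoxybenzene; 12 N,2-dimethoxy-N-methylacetamide
Product: 15 1-[4,5-bis(benzyloxy)-2-methoxyphenyl]-2-methoxyethan-1-one, via aryllithium 13 (not isolated), via lithium hemiaminal adduct 14 (not isolated)
Conditions: n-BuLi, THF, −78 °C; then 12, −78 → 0 °C; 1 M HCl work-up
Reagents that add atoms: none
Why: Bromine–lithium exchange followed by Weinreb ketone synthesis, in which the chelated tetrahedral adduct blocks over-addition; the sequence fixes the acyl position through the bromide and avoids the Lewis acids of a Friedel–Crafts methoxyacetylation, which would threaten the benzyl and ortho-methyl ethers and decarbonylate the acyl chloride.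

Step 9
Reactants: 6 1-iodo-3,5-dimethoxy-2,4,6-tris(methoxymethoxy)benzene; 15 1-[4,5-bis(benzyloxy)-2-methoxyphenyl]-2-methoxyethan-1-one; 16 carbon monoxide
Product: 17 1-[4,5-bis(benzyloxy)-2-methoxyphenyl]-3-[3,5-dimethoxy-2,4,6-tris(methoxymethoxy)phenyl]-2-methoxypropane-1,3-dione
Conditions: Pd(dba)2 (5 mol %), dppp (5 mol %), MgCl2, Et3N, CO (1 atm), 1,4-dioxane, 80 °C
Reagents that add atoms: none
Why: Oxidative addition of the C–I bond of 6 to Pd(0), CO insertion to an aroyl–Pd(II) species, and C-acylation of the magnesium enolate of 15 (soft enolisation by MgCl2/Et3N) with reductive elimination should form C4a–C4 and C4–C3, the more acidic product being held as its magnesium diketonate so that a second acylation is suppressed. The closest known reaction type is the palladium-catalysed carbonylative α-arylation of aryl ketones with aryl iodides to 1,3-diketones; a di-ortho-oxygenated iodide and an α-alkoxy ketone lie at the edge of that scope, which is why the risk of the route is placed here. No ring is closed, and the new stereocentre at the diketone C2 (future C3) forms as a racemate without consequence, since it is enolisable and becomes sp2 in step 10. The step needs carbonylation to outrun direct α-arylation and C-acylation to outrun O-acylation: the two ortho MOM-oxy groups retard direct aryl–enolate reductive elimination while favouring CO insertion, and the magnesium enolate chelated by the α-methoxy group should react through carbon. Regiochemistry cannot stray, because 6 has a single C–I bond on a mirror-symmetric ring and 15 has only one enolisable position.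

Step 10
Reactants: 17 1-[4,5-bis(benzyloxy)-2-methoxyphenyl]-3-[3,5-dimethoxy-2,4,6-tris(methoxymethoxy)phenyl]-2-methoxypropane-1,3-dione
Product: 20 2-[4,5-bis(benzyloxy)-2-methoxyphenyl]-5,7-dihydroxy-3,6,8-trimethoxy-4H-chromen-4-one, via triphenol diketone 18 (not isolated), via cyclic hemiketal 19 (not isolated)
Conditions: 3 M HCl in MeOH, 50 °C
Reagents that add atoms: none
Why: Acid-catalysed acetal solvolysis removes the three MOM groups, and either of the two equivalent ortho-hydroxyls then adds to the B-ring ketone (6-exo-trig hemiketalisation) and dehydrates to the chromone as in the closing stage of a Baker–Venkataraman flavone synthesis; benzyl ethers survive, ring B has no free ortho-hydroxyl, and the symmetric ring A makes any Wessely–Moser ring-opening and reclosure degenerate.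

Step 11
Reactants: 20 2-[4,5-bis(benzyloxy)-2-methoxyphenyl]-5,7-dihydroxy-3,6,8-trimethoxy-4H-chromen-4-one
Product: 21 2-(4,5-dihydroxy-2-methoxyphenyl)-5,7-dihydroxy-3,6,8-trimethoxy-4H-chromen-4-one (5,7,4',5'-tetrahydroxy-3,6,8,2'-tetramethoxyflavone)
Conditions: H2 (1 atm), 10% Pd/C, EtOAc/MeOH, rt
Reagents that add atoms: none
Why: Catalytic hydrogenolysis of the two aryl benzyl ethers, with the tetrasubstituted vinylogous-ester C2=C3 bond of the chromone and the aryl methyl ethers expected to be inert at 1 atm and room temperature.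

**Compound list**

1 | phloroglucinol (benzene-1,3,5-triol) | Oc1cc(O)cc(O)c1 | starting material
2 | 1,3,5-tris(methoxymethoxy)benzene | COCOc1cc(OCOC)cc(OCOC)c1 | intermediate
3 | 2,4-dibromo-1,3,5-tris(methoxymethoxy)benzene | COCOc1cc(OCOC)c(Br)c(OCOC)c1Br | intermediate
4 | 2,4-dimethoxy-1,3,5-tris(methoxymethoxy)benzene | COCOc1cc(OCOC)c(OC)c(OCOC)c1OC | intermediate
5 | [3,5-dimethoxy-2,4,6-tris(methoxymethoxy)phenyl]lithium | [Li]c1c(OCOC)c(OC)c(OCOC)c(OC)c1OCOC | intermediate (not isolated)
6 | 1-iodo-3,5-dimethoxy-2,4,6-tris(methoxymethoxy)benzene | COCOc1c(I)c(OCOC)c(OC)c(OCOC)c1OC | intermediate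
7 | 3,4-bis(benzyloxy)benzaldehyde | O=Cc1ccc(OCc2ccccc2)c(OCc2ccccc2)c1 | starting material
8 | 3,4-bis(benzyloxy)phenyl formate | O=COc1ccc(OCc2ccccc2)c(OCc2ccccc2)c1 | intermediate (not isolated)
9 | 3,4-bis(benzyloxy)phenol | Oc1ccc(OCc2ccccc2)c(OCc2ccccc2)c1 | intermediate
10 | 1,2-bis(benzyloxy)-4-methoxybenzene | COc1ccc(OCc2ccccc2)c(OCc2ccccc2)c1 | intermediate
11 | 1,2-bis(benzyloxy)-4-bromo-5-methoxybenzene | COc1cc(OCc2ccccc2)c(OCc2ccccc2)cc1Br | intermediate
12 | N,2-dimethoxy-N-methylacetamide (Weinreb amide of methoxyacetic acid) | COCC(=O)N(C)OC | starting material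
13 | [4,5-bis(benzyloxy)-2-methoxyphenyl]lithium | COc1cc(OCc2ccccc2)c(OCc2ccccc2)cc1[Li] | intermediate (not isolated)
14 | lithium 1-[4,5-bis(benzyloxy)-2-methoxyphenyl]-2-methoxy-1-[methoxy(methyl)amino]ethan-1-olate (racemic) | COCC(O[Li])(N(C)OC)c1cc(OCc2ccccc2)c(OCc2ccccc2)cc1OC | intermediate (not isolated)
15 | 1-[4,5-bis(benzyloxy)-2-methoxyphenyl]-2-methoxyethan-1-one | COCC(=O)c1cc(OCc2ccccc2)c(OCc2ccccc2)cc1OC | intermediate
16 | carbon monoxide | [C-]#[O+] | starting material
17 | 1-[4,5-bis(benzyloxy)-2-methoxyphenyl]-3-[3,5-dimethoxy-2,4,6-tris(methoxymethoxy)phenyl]-2-methoxypropane-1,3-dione (racemic at C2, enolisable) | COCOc1c(OC)c(OCOC)c(OC)c(OCOC)c1C(=O)C(OC)C(=O)c1cc(OCc2ccccc2)c(OCc2ccccc2)cc1OC | intermediate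
18 | 1-[4,5-bis(benzyloxy)-2-methoxyphenyl]-2-methoxy-3-(2,4,6-trihydroxy-3,5-dimethoxyphenyl)propane-1,3-dione (racemic, enolisable) | COc1cc(OCc2ccccc2)c(OCc2ccccc2)cc1C(=O)C(OC)C(=O)c1c(O)c(OC)c(O)c(OC)c1O | intermediate (not isolated)
19 | 2-[4,5-bis(benzyloxy)-2-methoxyphenyl]-2,5,7-trihydroxy-3,6,8-trimethoxy-2,3-dihydro-4H-chromen-4-one (racemic diastereomer mixture) | COc1cc(OCc2ccccc2)c(OCc2ccccc2)cc1C1(O)Oc2c(OC)c(O)c(OC)c(O)c2C(=O)C1OC | intermediate (not isolated)
20 | 2-[4,5-bis(benzyloxy)-2-methoxyphenyl]-5,7-dihydroxy-3,6,8-trimethoxy-4H-chromen-4-one | COc1cc(OCc2ccccc2)c(OCc2ccccc2)cc1-c1oc2c(OC)c(O)c(OC)c(O)c2c(=O)c1OC | intermediate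
21 | 2-(4,5-dihydroxy-2-methoxyphenyl)-5,7-dihydroxy-3,6,8-trimethoxy-4H-chromen-4-one (5,7,4',5'-tetrahydroxy-3,6,8,2'-tetramethoxyflavone) | COc1cc(O)c(O)cc1-c1oc2c(OC)c(O)c(OC)c(O)c2c(=O)c1OC | target

**Step count**

Total steps: 11. Longest linear sequence: 7 steps (steps 1–4, then 9–11; the B-ring branch, steps 5–8 then 9–11, is equally long).

**Steps most likely to fail**

Step 9. Oxidative addition and CO insertion at the doubly ortho-substituted, very electron-rich iodide may be slow, so protodeiodination or direct non-carbonylative arylation could take over. Acylation could also occur on the enolate oxygen, or magnesium chelation could strip an ortho MOM group at 80 °C. Fallback, an aldol–oxidation sequence in place of the carbonylation, setting out from 4 and 15 and returning at 17: 4 is lithiated as in step 4 to 5 and quenched with DMF, which should give, through lithium (dimethylamino)[3,5-dimethoxy-2,4,6-tris(methoxymethoxy)phenyl]methanolate F1, the aldehyde 3,5-dimethoxy-2,4,6-tris(methoxymethoxy)benzaldehyde F2 after aqueous work-up. Ketone 15 is deprotonated with LiHMDS (THF, −78 °C) to the chelated enolate lithium (Z)-1-[4,5-bis(benzyloxy)-2-methoxyphenyl]-2-methoxyethen-1-olate F3, whose geometry is immaterial. Aldol addition of this enolate to the aldehyde and aqueous quench should give 1-[4,5-bis(benzyloxy)-2-methoxyphenyl]-3-[3,5-dimethoxy-2,4,6-tris(methoxymethoxy)phenyl]-3-hydroxy-2-methoxypropan-1-one F4 as a diastereomer mixture. Dess–Martin periodinane (NaHCO3, CH2Cl2) should then oxidise the carbinol to diketone 17, C4 now coming from DMF.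

Step 3. Reductive loss of bromine may compete with substitution, or the reaction may stall after the first methoxylation at the doubly flanked positions. Fallback, which installs each oxygen by directed metalation and borate oxidation instead of copper substitution, setting out from 2 and returning at 4 (steps 2 and 3 are bypassed). n-BuLi (THF, 0 °C) should give [2,4,6-tris(methoxymethoxy)phenyl]lithium F5. B(OMe)3 converts it into dimethyl [2,4,6-tris(methoxymethoxy)phenyl]boronate F6, and H2O2/NaOH oxidises this to 2,4,6-tris(methoxymethoxy)phenol F7. MeI/K2CO3 gives 2-methoxy-1,3,5-tris(methoxymethoxy)benzene F8. The same sequence is repeated at one of the two equivalent remaining C–H positions: [3-methoxy-2,4,6-tris(methoxymethoxy)phenyl]lithium F9, then dimethyl [3-methoxy-2,4,6-tris(methoxymethoxy)phenyl]boronate F10, then 3-methoxy-2,4,6-tris(methoxymethoxy)phenol F11. A final methylation with MeI/K2CO3 should give 4.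

Step 10. Acid-catalysed retro-Claisen methanolysis of the hindered diketone may compete with ring closure, the sequence may stall at the hemiketal, or the benzyl ethers may erode on prolonged heating in acid. Fallback, which separates unmasking from ring closure and removes the nucleophilic solvent, setting out from 17 and returning at 20: the MOM ethers are cleaved with TFA in CH2Cl2 at 0 °C, and the triphenol 18, in equilibrium with hemiketal 19, is isolated after aqueous work-up. It is then dehydrated in a separate operation with catalytic p-TsOH in toluene under azeotropic removal of water to give 20. This fallback makes no compound outside the compound list (F0).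

**Further compounds**

F1 | step 9 | lithium (dimethylamino)[3,5-dimethoxy-2,4,6-tris(methoxymethoxy)phenyl]methanolate | COCOc1c(C(O[Li])N(C)C)c(OCOC)c(OC)c(OCOC)c1OC
F2 | step 9 | 3,5-dimethoxy-2,4,6-tris(methoxymethoxy)benzaldehyde | COCOc1c(C=O)c(OCOC)c(OC)c(OCOC)c1OC
F3 | step 9 | lithium (Z)-1-[4,5-bis(benzyloxy)-2-methoxyphenyl]-2-methoxyethen-1-olate | CO/C=C(\O[Li])c1cc(OCc2ccccc2)c(OCc2ccccc2)cc1OC
F4 | step 9 | 1-[4,5-bis(benzyloxy)-2-methoxyphenyl]-3-[3,5-dimethoxy-2,4,6-tris(methoxymethoxy)phenyl]-3-hydroxy-2-methoxypropan-1-one (diastereomer mixture) | COCOc1c(OC)c(OCOC)c(OC)c(OCOC)c1C(O)C(OC)C(=O)c1cc(OCc2ccccc2)c(OCc2ccccc2)cc1OC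
F5 | step 3 | [2,4,6-tris(methoxymethoxy)phenyl]lithium | [Li]c1c(OCOC)cc(OCOC)cc1OCOC
F6 | step 3 | dimethyl [2,4,6-tris(methoxymethoxy)phenyl]boronate | COB(OC)c1c(OCOC)cc(OCOC)cc1OCOC
F7 | step 3 | 2,4,6-tris(methoxymethoxy)phenol | Oc1c(OCOC)cc(OCOC)cc1OCOC
F8 | step 3 | 2-methoxy-1,3,5-tris(methoxymethoxy)benzene | COc1c(OCOC)cc(OCOC)cc1OCOC
F9 | step 3 | [3-methoxy-2,4,6-tris(methoxymethoxy)phenyl]lithium | [Li]c1c(OCOC)cc(OCOC)c(OC)c1OCOC
F10 | step 3 | dimethyl [3-methoxy-2,4,6-tris(methoxymethoxy)phenyl]boronate | COB(OC)c1c(OCOC)cc(OCOC)c(OC)c1OCOC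
F11 | step 3 | 3-methoxy-2,4,6-tris(methoxymethoxy)phenol | Oc1c(OCOC)cc(OCOC)c(OC)c1OCOC
F0 | step 10 | none | none
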